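Ring A of the trans-decalin (C1–C5 and C10, clerodane numbering) is read as a Diels–Alder retron: C4 (exocyclic methylene, formerly a silyl enol ether) and C1 (hydroxyl, formerly a boronate) lie 1,4 to each other in a six-membered ring whose C5–C10 bond is shared with ring B. An intramolecular Diels–Alder reaction of an acyclic polyene, in which a 2-silyloxydiene (C2=C3–C4=C5) and an (E)-alkenylboronate (C10=C1) are joined by the C6–C9 chain with a Z-olefin, closes rings A and B in one operation and sets C1, C5 and C10. The precursor comes from an Evans aldol/Fráter–Seebach fragment, unmasked through a metathesis-derived lactone.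

Key step: step 14

Remark on numbering: clerodane numbering is used for every intermediate (ring A: C1, C2, C3, C4, C5, C10; ring B: C5, C6, C7, C8, C9, C10; C17, C19 and C20 are the methyl groups on C8, C5 and C9; C18 is the exocyclic methylene carbon; side chain C11–C16). β is the face of the decalin that carries the C5 and C9 methyl groups, α the opposite face.

Assumption: Z-enol borinates made with (+)-Ipc2BOTf, the reagent derived from (−)-α-pinene, add to the re face of aldehydes. The butenolide is carried as a 3-furyl group until the last step.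

Step 1
Reactants: 1 furan-3-carbaldehyde
Product: 2 3-(2-methoxyethenyl)furan (E/Z mixture)
Conditions: MeOCH2PPh3Cl, KOt-Bu, THF, 0 °C to rt
Reagents that add atoms: (methoxymethyl)triphenylphosphonium chloride, [Cl-].COC[P+](c1ccccc1)(c1ccccc1)c1ccccc1
Why: Wittig methoxymethylenation homologates the aromatic aldehyde by one carbon to the enol ether; no stereocentre is formed and the olefin geometry is irrelevant.

Step 2
Reactants: 2 3-(2-methoxyethenyl)furan
Product: 3 2-(furan-3-yl)acetaldehyde
Conditions: 2 M HCl, THF, 0 °C to rt; used crude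
Reagents that add atoms: water, O
Why: Acid-catalysed enol ether hydrolysis releases the aldehyde (future C11, with C12 and the C13–C16 ring attached) under conditions mild and brief enough for the furan; no stereocentre is formed.

Step 3
Reactants: 4 (R)-4-benzyloxazolidin-2-one; 5 3-methylbut-2-enoyl chloride
Product: 6 (R)-4-benzyl-3-(3-methylbut-2-enoyl)oxazolidin-2-one
Conditions: n-BuLi, THF, −78 °C; then 5, −78 to 0 °C
Reagents that add atoms: none
Why: N-acylation of the lithiated oxazolidinone with the acid chloride installs the chiral auxiliary; the existing stereocentre is untouched.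

Step 4
Reactants: 6 (R)-4-benzyl-3-(3-methylbut-2-enoyl)oxazolidin-2-one; 3 2-(furan-3-yl)acetaldehyde
Product: 8 (R)-4-benzyl-3-[(2R,3S)-4-(furan-3-yl)-3-hydroxy-2-(prop-1-en-2-yl)butanoyl]oxazolidin-2-one, via dibutylboron dienolate 7 (not isolated)
Conditions: n-Bu2BOTf, Et3N, CH2Cl2, −78 to 0 °C; then 3, −78 °C; H2O2, MeOH, pH 7 buffer
Reagents that add atoms: none
Why: Evans syn-aldol reaction of the Z boron dienolate formed by γ-deprotonation (deconjugative enolization), which reacts at its α-carbon through a Zimmerman–Traxler chair in which the (R)-benzyl auxiliary exposes the re face of the aldehyde, sets the C11 carbinol centre (S) and delivers the α-isopropenyl group (C8, C17), the C9–H centre being only temporary.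

Step 5
Reactants: 8 aldol adduct
Product: 9 prop-2-enyl (2R,3S)-4-(furan-3-yl)-3-hydroxy-2-(prop-1-en-2-yl)butanoate
Conditions: allyl alcohol, n-BuLi, THF, −20 to 0 °C
Reagents that add atoms: prop-2-en-1-ol (allyl alcohol), C=CCO
Why: Transesterification by lithium allyloxide at the exocyclic imide carbonyl releases the auxiliary and gives the allyl ester whose O-allyl group will supply C6 and C7; C11 is not affected and any epimerization at C9 is harmless because that centre is re-formed in step 6.

Step 6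
Reactants: 9 allyl β-hydroxy ester
Product: 11 prop-2-enyl (2R,3S)-4-(furan-3-yl)-3-hydroxy-2-methyl-2-(prop-1-en-2-yl)butanoate, via dilithium alkoxide dienolate 10 (not isolated)
Conditions: LiN(i-Pr)2 (2.4 equiv), THF/DMPU, −78 to −45 °C; then MeI, −78 to −30 °C
Reagents that add atoms: iodomethane, CI
Why: Fráter–Seebach alkylation: the lithium-chelated alkoxide dienolate is methylated at the α-carbon on the face opposite the C12 substituent of the chelate ring, which places the new C20 methyl anti to the C11 hydroxyl and sets the quaternary C9 centre, while the low temperature prevents ester-enolate Claisen rearrangement of the allyl ester.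

Step 7
Reactants: 11 quaternary β-hydroxy ester
Product: 12 prop-2-enyl (2R,3S)-3-[(tert-butyldimethylsilyl)oxy]-4-(furan-3-yl)-2-methyl-2-(prop-1-en-2-yl)butanoate
Conditions: TBSOTf, 2,6-lutidine, CH2Cl2, 0 °C
Reagents that add atoms: tert-butyldimethylsilyl trifluoromethanesulfonate, CC(C)(C)[Si](C)(C)OS(=O)(=O)C(F)(F)F
Why: Silylation with the silyl triflate protects the hindered C11 hydroxyl as a TBS ether that survives steps 8–14; no stereocentre is changed.

Step 8
Reactants: 12 TBS-protected allyl ester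
Product: 13 (3R)-3-[(1S)-1-[(tert-butyldimethylsilyl)oxy]-2-(furan-3-yl)ethyl]-3,4-dimethyl-3,6-dihydro-2H-pyran-2-one
Conditions: second-generation Grubbs catalyst RuCl2(=CHPh)(PCy3)(H2IMes) (10 mol %), toluene, 80 °C
Reagents that add atoms: none
Why: Ring-closing metathesis between the allyl ester olefin and the isopropenyl group, helped by the quaternary C9 (Thorpe–Ingold effect), forms the trisubstituted C7=C8 bond inside a six-membered lactone, which fixes its Z geometry (C6 cis to C9); no stereocentre is formed and the quaternary C9 blocks migration of the olefin into conjugation.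

Step 9
Reactants: 13 unsaturated δ-lactone
Product: 14 (3R)-3-[(1S)-1-[(tert-butyldimethylsilyl)oxy]-2-(furan-3-yl)ethyl]-3,4-dimethyl-3,6-dihydro-2H-pyran-2-ol (lactol, anomer mixture)
Conditions: i-Bu2AlH, CH2Cl2, −78 °C; aq. KNaC4H4O6
Reagents that add atoms: none
Why: Partial hydride reduction of the hindered α,α-disubstituted lactone stops at the tetrahedral aluminate and gives the lactol (C10 at the aldehyde level); the new anomeric centre disappears in step 10.

Step 10
Reactants: 14 lactol
Product: 15 (2Z,4R,5S)-5-[(tert-butyldimethylsilyl)oxy]-6-(furan-3-yl)-3,4-dimethyl-4-[(E)-2-(4,4,5,5-tetramethyl-1,3,2-dioxaborolan-2-yl)ethenyl]hex-2-en-1-ol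
Conditions: CH2(Bpin)2, lithium 2,2,6,6-tetramethylpiperidide (2.5 equiv), THF, 0 °C; then 14, −78 °C to rt
Reagents that add atoms: 2,2'-methylenebis(4,4,5,5-tetramethyl-1,3,2-dioxaborolane), CC1(C)OB(CB2OC(C)(C)C(C)(C)O2)OC1(C)C
Why: Boron-Wittig olefination: the lithiated geminal bis(boronate) adds to the open hydroxy-aldehyde form of the lactol and syn B–O elimination gives the (E)-alkenyl pinacol boronate (C10=C1) while freeing the Z-allylic C6 alcohol; no stereocentre is formed and the E geometry follows from the elimination that places C9 anti to the remaining boryl group.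

Step 11
Reactants: 15 Z-allylic alcohol
Product: 16 (2Z,4R,5S)-5-[(tert-butyldimethylsilyl)oxy]-6-(furan-3-yl)-3,4-dimethyl-4-[(E)-2-(4,4,5,5-tetramethyl-1,3,2-dioxaborolan-2-yl)ethenyl]hex-2-enal
Conditions: MnO2, CH2Cl2, rt
Reagents that add atoms: none
Why: Chemoselective MnO2 oxidation of the primary allylic alcohol gives the Z-enal (C6 aldehyde) without touching the alkenylboronate, the furan or the silyl ether, and the neutral conditions preserve the Z geometry; no stereocentre is formed.

Step 12
Reactants: 16 Z-enal; 17 pent-1-en-3-one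
Product: 19 (4R,5S,6Z,8R,9S)-9-[(tert-butyldimethylsilyl)oxy]-10-(furan-3-yl)-5-hydroxy-4,7,8-trimethyl-8-[(E)-2-(4,4,5,5-tetramethyl-1,3,2-dioxaborolan-2-yl)ethenyl]deca-1,6-dien-3-one, via diisopinocampheylboron enolate 18 (not isolated)
Conditions: (+)-Ipc2BOTf, i-Pr2NEt, CH2Cl2, −78 °C; then 16, −78 to −20 °C; MeOH, pH 7 buffer (non-oxidative work-up)
Reagents that add atoms: none
Why: Boron-mediated syn-aldol addition of the Z enol borinate of the vinyl ketone through a chair transition state, in which the isopinocampheyl ligands direct the enolate to the re face of the aldehyde, sets the C6 carbinol centre (the C5 methyl centre is erased in step 13), and the non-oxidative work-up keeps the alkenylboronate.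

Step 13
Reactants: 19 β-hydroxy vinyl ketone
Product: 20 (3Z,5S,6Z,8R,9S)-3,5,9-tris[(tert-butyldimethylsilyl)oxy]-10-(furan-3-yl)-4,7,8-trimethyl-8-[(E)-2-(4,4,5,5-tetramethyl-1,3,2-dioxaborolan-2-yl)ethenyl]deca-1,3,6-triene
Conditions: TBSOTf (3 equiv), Et3N, CH2Cl2, −78 to 0 °C
Reagents that add atoms: tert-butyldimethylsilyl trifluoromethanesulfonate, CC(C)(C)[Si](C)(C)OS(=O)(=O)C(F)(F)F
Why: Silyl triflate/amine soft enolization silylates the C6 hydroxyl and converts the vinyl ketone, which can enolize only toward C5, into the 2-silyloxydiene, the Z enol ether (branched C6 cis to the silyloxy group, small C19 methyl cis to the vinyl group) being favoured by allylic strain; C6 is retained and the C5 stereocentre disappears.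

Step 14
Reactants: 20 silyloxydiene alkenylboronate
Product: 21 trans-fused cycloadduct (ring A silyl enol ether C3=C4–OTBS, ring B olefin C7=C8; 1α-Bpin, 5β-methyl, 6β-OTBS, 9β-methyl, 9α-[(1S)-1-(TBS-oxy)-2-(furan-3-yl)ethyl], 10α-H)
Conditions: toluene (0.01 M), BHT, 170 °C, sealed tube
Reagents that add atoms: none
Why: Thermal concerted [4+2] cycloaddition in which the electron-rich 2-silyloxydiene C2=C3–C4(OTBS)=C5 adds suprafacially to the (E)-alkenylboronate C10=C1, forming the C5–C10 and C1–C2 bonds together; the closest known reaction type is the type 1 intramolecular Diels–Alder reaction of 1,3,9-decatrienes, here with an alkenylboronate as dienophile. Ring B closes through the C5–C10 bond across the four-atom C6–C9 tether (six-membered, half-chair with the cis olefin inside) and ring A is the new cyclohexene carrying the C3=C4 silyl enol ether, the two rings being formed in the fused mode. C5 is set by diene-face selection from the C6 stereocentre: allylic 1,3-strain keeps C6–H in the diene plane next to the C4 silyloxy group, the tether on one face and the C6 silyloxy group on the other, so that this group ends equatorial and cis to the angular C19 methyl. C10 follows from the anti (trans-decalin) transition state, in which the small H10 rather than the quaternary C9 lies over the diene, and in which the C9 methyl rather than the larger C11 chain becomes axial. C1 follows from the E geometry of the dienophile, which keeps boron trans to C9 and therefore cis to H10 (equatorial, the future 1α-hydroxyl). The selectivities needed are trans over cis ring fusion and one diene face; they are secured by the Z-C7=C8 bond and quaternary C9 that preorganise the tether, by the C6 silyloxy stereocentre and by the Z enol ether geometry, since only that diene isomer can reach the dienophile.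

Step 15
Reactants: 21 cycloadduct
Product: 22 4-ketone 6β,11-diol (1α-Bpin, C7=C8 olefin, furan retained)
Conditions: HF·pyridine, pyridine, THF, 0 °C to rt
Reagents that add atoms: none
Why: Fluoride-mediated desilylation protonates the silyl enol ether at C3 to release the C4 ketone and cleaves both TBS ethers, while the secondary alkyl pinacol boronate and the furan are retained; no stereocentre can epimerize because C5 is quaternary.

Step 16
Reactants: 22 keto diol
Product: 23 6β,11-diacetate
Conditions: Ac2O, DMAP, pyridine, 40 °C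
Reagents that add atoms: acetic anhydride, CC(=O)OC(C)=O
Why: DMAP-catalysed acylation acetylates the two secondary alcohols at C6 and C11 while the C1 oxygen is still masked as the boronate, so the later free 1-hydroxyl needs no protecting group; the β-acetoxy ketone cannot eliminate because C5 is quaternary.

Step 17
Reactants: 23 diacetate
Product: 25 7α,8α-diol, via cyclic osmate ester 24 (not isolated)
Conditions: OsO4 (1.1 equiv), pyridine, THF, 0 °C to rt; then aq. NaHSO3
Reagents that add atoms: osmium tetroxide, O=[Os](=O)(=O)=O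
Why: Syn-dihydroxylation ([3+2] addition of OsO4, then reductive hydrolysis of the osmate ester) occurs on the α face of the trisubstituted C7=C8 bond, opposite the two axial methyl groups at C5 and C9, and sets C7 and C8 as the cis-7α,8α-diol; the aromatic furan should react more slowly than the olefin and the amine-oxide-free procedure spares the C–B bond.

Step 18
Reactants: 25 7α,8α-diol
Product: 26 7α-(2-methylpropanoate)
Conditions: (i-PrCO)2O, DMAP, Et3N, CH2Cl2, rt
Reagents that add atoms: 2-methylpropanoic anhydride (isobutyric anhydride), CC(C)C(=O)OC(=O)C(C)C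
Why: DMAP-catalysed acylation esterifies the secondary 7-hydroxyl, the tertiary 8-hydroxyl being unreactive under these conditions, so no protection is needed; no stereocentre is changed.

Step 19
Reactants: 26 keto triester
Product: 27 4(18)-methylene compound
Conditions: Zn, CH2Br2, TiCl4, THF, 0 °C to rt
Reagents that add atoms: dibromomethane, BrCBr
Why: Takai–Lombardo methylenation with the non-basic CH2(ZnBr)2/TiCl4 reagent converts the hindered, enolizable C4 ketone next to quaternary C5 into the exocyclic olefin without attacking the three esters, the boronate or the furan; no stereocentre is formed.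

Step 20
Reactants: 27 alkylboronate
Product: 28 1α-alcohol (furan analogue of the target)
Conditions: NaBO3·4H2O, THF/H2O, rt
Reagents that add atoms: sodium perborate (NaBO3·4H2O), [Na+].[Na+].O[B-]1(O)OO[B-](O)(O)OO1
Why: Oxidation of the secondary alkylboronate proceeds by 1,2-migration of C1 from boron to oxygen with retention and gives the equatorial 1α-alcohol set in step 14, the mild reagent leaving the esters, the exocyclic olefin and the furan intact.

Step 21
Reactants: 28 3-furyl alcohol
Product: 31 CNP0254453.1 (target), via furan endoperoxide 29 (not isolated), via hydroxybutenolide 30 (not isolated)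
Conditions: O2, hν, tetraphenylporphyrin (cat.), i-Pr2NEt, CH2Cl2, −78 °C; then NaBH4, EtOH, 0 °C; dilute HCl
Reagents that add atoms: dioxygen, O=O
Why: Singlet-oxygen [4+2] addition to the furan and Kornblum–DeLaMare-type fragmentation of the endoperoxide, in which the hindered amine removes the less hindered C15–H, give the 4-substituted 5-hydroxybutenolide (C15 carbonyl), and NaBH4 reduction of its ring-opened aldehyde with relactonization on acidification gives the 13-en-15,16-olide; no ring stereocentre is touched and the slower ene reaction of the 1,1-disubstituted olefin should not compete.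

Compound list

1 | furan-3-carbaldehyde | O=Cc1ccoc1 | starting material
2 | 3-(2-methoxyethenyl)furan (E/Z mixture) | COC=Cc1ccoc1 | intermediate
3 | 2-(furan-3-yl)acetaldehyde | O=CCc1ccoc1 | intermediate
4 | (R)-4-benzyloxazolidin-2-one | O=C1N[C@H](Cc2ccccc2)CO1 | starting material
5 | 3-methylbut-2-enoyl chloride | CC(C)=CC(Cl)=O | starting material
6 | (R)-4-benzyl-3-(3-methylbut-2-enoyl)oxazolidin-2-one | CC(C)=CC(=O)N1[C@H](Cc2ccccc2)COC1=O | intermediate
7 | Z-dibutylboron dienolate of 6 | CCCCB(CCCC)O/C(=C\C(C)=C)N1[C@H](Cc2ccccc2)COC1=O | intermediate (not isolated)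
8 | (R)-4-benzyl-3-[(2R,3S)-4-(furan-3-yl)-3-hydroxy-2-(prop-1-en-2-yl)butanoyl]oxazolidin-2-one | O=C(N1[C@H](Cc2ccccc2)COC1=O)[C@H](C(C)=C)[C@H](Cc3ccoc3)O | intermediate
9 | prop-2-enyl (2R,3S)-4-(furan-3-yl)-3-hydroxy-2-(prop-1-en-2-yl)butanoate | C=CCOC(=O)[C@H](C(C)=C)[C@H](Cc1ccoc1)O | intermediate
10 | dilithium alkoxide dienolate of 9 | C=CCOC(O[Li])=C(C(C)=C)[C@H](Cc1ccoc1)O[Li] | intermediate (not isolated)
11 | prop-2-enyl (2R,3S)-4-(furan-3-yl)-3-hydroxy-2-methyl-2-(prop-1-en-2-yl)butanoate | C=CCOC(=O)[C@](C)(C(C)=C)[C@H](Cc1ccoc1)O | intermediate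
12 | prop-2-enyl (2R,3S)-3-[(tert-butyldimethylsilyl)oxy]-4-(furan-3-yl)-2-methyl-2-(prop-1-en-2-yl)butanoate | C=CCOC(=O)[C@](C)(C(C)=C)[C@H](Cc1ccoc1)O[Si](C)(C)C(C)(C)C | intermediate
13 | (3R)-3-[(1S)-1-[(tert-butyldimethylsilyl)oxy]-2-(furan-3-yl)ethyl]-3,4-dimethyl-3,6-dihydro-2H-pyran-2-one | O=C1OCC=C(C)[C@]1(C)[C@H](Cc2ccoc2)O[Si](C)(C)C(C)(C)C | intermediate
14 | (3R)-3-[(1S)-1-[(tert-butyldimethylsilyl)oxy]-2-(furan-3-yl)ethyl]-3,4-dimethyl-3,6-dihydro-2H-pyran-2-ol (anomer mixture) | OC1OCC=C(C)[C@]1(C)[C@H](Cc2ccoc2)O[Si](C)(C)C(C)(C)C | intermediate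
15 | (2Z,4R,5S)-5-[(tert-butyldimethylsilyl)oxy]-6-(furan-3-yl)-3,4-dimethyl-4-[(E)-2-(4,4,5,5-tetramethyl-1,3,2-dioxaborolan-2-yl)ethenyl]hex-2-en-1-ol | OC/C=C(/C)[C@@](C)(/C=C/B1OC(C)(C)C(C)(C)O1)[C@H](Cc2ccoc2)O[Si](C)(C)C(C)(C)C | intermediate
16 | (2Z,4R,5S)-5-[(tert-butyldimethylsilyl)oxy]-6-(furan-3-yl)-3,4-dimethyl-4-[(E)-2-(4,4,5,5-tetramethyl-1,3,2-dioxaborolan-2-yl)ethenyl]hex-2-enal | O=C/C=C(/C)[C@@](C)(/C=C/B1OC(C)(C)C(C)(C)O1)[C@H](Cc2ccoc2)O[Si](C)(C)C(C)(C)C | intermediate
17 | pent-1-en-3-one | C=CC(=O)CC | starting material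
18 | Z-(+)-diisopinocampheylboron enolate of 17 | C=C/C(OB([C@H]1C[C@H]2C[C@@H]([C@@H]1C)C2(C)C)[C@H]1C[C@H]2C[C@@H]([C@@H]1C)C2(C)C)=C/C | intermediate (not isolated)
19 | (4R,5S,6Z,8R,9S)-9-[(tert-butyldimethylsilyl)oxy]-10-(furan-3-yl)-5-hydroxy-4,7,8-trimethyl-8-[(E)-2-(4,4,5,5-tetramethyl-1,3,2-dioxaborolan-2-yl)ethenyl]deca-1,6-dien-3-one | C=CC(=O)[C@H](C)[C@@H](O)/C=C(/C)[C@@](C)(/C=C/B1OC(C)(C)C(C)(C)O1)[C@H](Cc2ccoc2)O[Si](C)(C)C(C)(C)C | intermediate
20 | (3Z,5S,6Z,8R,9S)-3,5,9-tris[(tert-butyldimethylsilyl)oxy]-10-(furan-3-yl)-4,7,8-trimethyl-8-[(E)-2-(4,4,5,5-tetramethyl-1,3,2-dioxaborolan-2-yl)ethenyl]deca-1,3,6-triene | C=C/C(O[Si](C)(C)C(C)(C)C)=C(\C)[C@@H](O[Si](C)(C)C(C)(C)C)/C=C(/C)[C@@](C)(/C=C/B1OC(C)(C)C(C)(C)O1)[C@H](Cc2ccoc2)O[Si](C)(C)C(C)(C)C | intermediate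
21 | trans-fused cycloadduct: C3=C4 enol TBS ether, C7=C8 olefin, 1α-Bpin, 5β-methyl, 6β-OTBS, 9β-methyl, 9α-[(1S)-1-(TBS-oxy)-2-(furan-3-yl)ethyl], 10α-H | CC(C)(C)[Si](C)(C)OC1=CC[C@@H](B2OC(C)(C)C(C)(C)O2)[C@H]3[C@@]1(C)[C@@H](O[Si](C)(C)C(C)(C)C)C=C(C)[C@]3(C)[C@H](Cc4ccoc4)O[Si](C)(C)C(C)(C)C | intermediate
22 | 4-ketone 6β,11-diol (1α-Bpin, C7=C8 olefin) | O=C1CC[C@@H](B2OC(C)(C)C(C)(C)O2)[C@H]3[C@@]1(C)[C@@H](O)C=C(C)[C@]3(C)[C@H](Cc4ccoc4)O | intermediate
23 | 4-ketone 6β,11-diacetate (1α-Bpin, C7=C8 olefin) | O=C1CC[C@@H](B2OC(C)(C)C(C)(C)O2)[C@H]3[C@@]1(C)[C@@H](OC(C)=O)C=C(C)[C@]3(C)[C@H](Cc4ccoc4)OC(C)=O | intermediate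
24 | cyclic 7α,8α-osmate ester of 23 (pyridine ligands not shown) | O=C1CC[C@@H](B2OC(C)(C)C(C)(C)O2)[C@H]3[C@@]1(C)[C@@H](OC(C)=O)[C@H](O[Os](=O)(=O)O5)[C@@]5(C)[C@]3(C)[C@H](Cc4ccoc4)OC(C)=O | intermediate (not isolated)
25 | 4-ketone 6β,11-diacetate 7α,8α-diol (1α-Bpin) | O=C1CC[C@@H](B2OC(C)(C)C(C)(C)O2)[C@H]3[C@@]1(C)[C@@H](OC(C)=O)[C@H](O)[C@](C)(O)[C@]3(C)[C@H](Cc4ccoc4)OC(C)=O | intermediate
26 | 4-ketone 6β,11-diacetate 7α-(2-methylpropanoate) 8α-ol (1α-Bpin) | O=C1CC[C@@H](B2OC(C)(C)C(C)(C)O2)[C@H]3[C@@]1(C)[C@@H](OC(C)=O)[C@H](OC(=O)C(C)C)[C@](C)(O)[C@]3(C)[C@H](Cc4ccoc4)OC(C)=O | intermediate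
27 | 4(18)-methylene 6β,11-diacetate 7α-(2-methylpropanoate) 8α-ol (1α-Bpin) | C=C1CC[C@@H](B2OC(C)(C)C(C)(C)O2)[C@H]3[C@@]1(C)[C@@H](OC(C)=O)[C@H](OC(=O)C(C)C)[C@](C)(O)[C@]3(C)[C@H](Cc4ccoc4)OC(C)=O | intermediate
28 | 1α-alcohol with 3-furyl side chain (furan analogue of the target) | C=C1CC[C@@H](O)[C@H]3[C@@]1(C)[C@@H](OC(C)=O)[C@H](OC(=O)C(C)C)[C@](C)(O)[C@]3(C)[C@H](Cc4ccoc4)OC(C)=O | intermediate
29 | furan endoperoxide of 28 (2,3,7-trioxabicyclo[2.2.1]hept-5-ene, isomer mixture) | C=C1CC[C@@H](O)[C@H]3[C@@]1(C)[C@@H](OC(C)=O)[C@H](OC(=O)C(C)C)[C@](C)(O)[C@]3(C)[C@H](CC4=CC5OOC4O5)OC(C)=O | intermediate (not isolated)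
30 | 16-hydroxy-13-en-15,16-olide (γ-hydroxybutenolide, epimer mixture at C16) | C=C1CC[C@@H](O)[C@H]3[C@@]1(C)[C@@H](OC(C)=O)[C@H](OC(=O)C(C)C)[C@](C)(O)[C@]3(C)[C@H](CC4=CC(=O)OC4O)OC(C)=O | intermediate (not isolated)
31 | CNP0254453.1 | C=C1CC[C@@H](O)[C@H]2[C@@]1(C)[C@@H](OC(C)=O)[C@H](OC(=O)C(C)C)[C@](C)(O)[C@]2(C)[C@H](CC1=CC(=O)OC1)OC(C)=O | target

Total step count: 21 steps.
Longest linear sequence: 20 steps (steps 1, 2 and 4–21, from furan-3-carbaldehyde); step 3 is a one-step branch.

Steps most likely to fail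

Step 14. What may go wrong: the boronate activates the dienophile only weakly, so the cycloaddition may be slow enough for 1,5-hydrogen shift in the diene to compete, or closure through the syn (cis-fused) transition state may erode the ring-fusion selectivity. The fallback uses a carbonyl-activated dienophile and exchanges carboxyl for boron afterwards; it sets out from lactol 14 and comes back at cycloadduct 21. Lactol 14 is olefinated with allyl (triphenylphosphoranylidene)acetate (toluene, 80 °C) to the allyl (E)-enoate Z-allylic alcohol F1, and MnO2 gives the enoate enal F2. The aldol reaction of step 12 with 17 then gives the enoate β-hydroxy vinyl ketone F3, and TBSOTf/Et3N gives the enoate silyloxydiene F4. The acrylate-type dienophile should now cyclize at about 110 °C, or with Me2AlCl at low temperature, through the ester-endo, trans-fused transition state to the allyl ester cycloadduct F5. Pd(PPh3)4/morpholine removes the allyl group to give the C1 carboxylic acid F6, and N-hydroxyphthalimide with N,N'-diisopropylcarbodiimide gives the N-acyloxyphthalimide ester F7. Decarboxylative borylation (B2cat2, DMAc, blue light; then pinacol, Et3N) returns 21, the C1 radical being borylated on the α face, away from the axial C5 methyl.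

Step 13. What may go wrong: unselective enol silylation, giving both geometries of the tetrasubstituted enol ether, of which only the Z isomer can cyclize. The fallback fixes the geometry with a temporary ring; it sets out from 19 and comes back at 22. Ketol 19 is treated with 1,3-dichloro-1,1,3,3-tetraisopropyldisiloxane, AgOTf and Et3N (CH2Cl2, −40 to 0 °C). Silylation of the C6 hydroxyl and intramolecular enol silylation can close the eight-membered ring only with the cis enol ether, giving the cyclic disiloxanediyl dienol ether F8. The ring is flexible enough to keep the C6 oxygen on the face opposite the tether. Heating as in step 14 gives the disiloxane-bridged cycloadduct F9, and HF·pyridine as in step 15 gives 22.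

Step 12. What may go wrong: insufficient or reversed facial selectivity of the reagent-controlled enolate addition at the hindered Z-enal, giving a mixture of C6 epimers. The fallback uses auxiliary control; it sets out from 16 and comes back at 19. Commercial (R)-4-benzyl-3-propanoyloxazolidin-2-one is enolized with n-Bu2BOTf/Et3N and added to 16 (non-oxidative work-up); re-face attack, as in step 4, gives the Evans syn-aldol imide F10. MeONHMe·HCl/AlMe3 converts it into the Weinreb amide F11, and CH2=CHMgBr (THF, −78 to 0 °C) gives 19.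

Further compounds

F1 | step 14 | prop-2-enyl (2E,4R,5Z)-4-[(1S)-1-[(tert-butyldimethylsilyl)oxy]-2-(furan-3-yl)ethyl]-7-hydroxy-4,5-dimethylhepta-2,5-dienoate | OC/C=C(/C)[C@@](C)(/C=C/C(=O)OCC=C)[C@H](Cc1ccoc1)O[Si](C)(C)C(C)(C)C
F2 | step 14 | prop-2-enyl (2E,4R,5Z)-4-[(1S)-1-[(tert-butyldimethylsilyl)oxy]-2-(furan-3-yl)ethyl]-4,5-dimethyl-7-oxohepta-2,5-dienoate | O=C/C=C(/C)[C@@](C)(/C=C/C(=O)OCC=C)[C@H](Cc1ccoc1)O[Si](C)(C)C(C)(C)C
F3 | step 14 | enoate analogue of 19 (allyl (E)-enoate in place of the alkenylboronate) | C=CC(=O)[C@H](C)[C@@H](O)/C=C(/C)[C@@](C)(/C=C/C(=O)OCC=C)[C@H](Cc1ccoc1)O[Si](C)(C)C(C)(C)C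
F4 | step 14 | enoate analogue of 20 (tris-TBS Z-silyloxydiene with allyl (E)-enoate) | C=C/C(O[Si](C)(C)C(C)(C)C)=C(\C)[C@@H](O[Si](C)(C)C(C)(C)C)/C=C(/C)[C@@](C)(/C=C/C(=O)OCC=C)[C@H](Cc1ccoc1)O[Si](C)(C)C(C)(C)C
F5 | step 14 | trans-fused cycloadduct with 1α-(prop-2-enyloxycarbonyl) group in place of Bpin | CC(C)(C)[Si](C)(C)OC1=CC[C@@H](C(=O)OCC=C)[C@H]2[C@@]1(C)[C@@H](O[Si](C)(C)C(C)(C)C)C=C(C)[C@]2(C)[C@H](Cc3ccoc3)O[Si](C)(C)C(C)(C)C
F6 | step 14 | trans-fused cycloadduct 1α-carboxylic acid | CC(C)(C)[Si](C)(C)OC1=CC[C@@H](C(=O)O)[C@H]2[C@@]1(C)[C@@H](O[Si](C)(C)C(C)(C)C)C=C(C)[C@]2(C)[C@H](Cc3ccoc3)O[Si](C)(C)C(C)(C)C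
F7 | step 14 | 1,3-dioxoisoindolin-2-yl ester of F6 | CC(C)(C)[Si](C)(C)OC1=CC[C@@H](C(=O)ON4C(=O)c5ccccc5C4=O)[C@H]2[C@@]1(C)[C@@H](O[Si](C)(C)C(C)(C)C)C=C(C)[C@]2(C)[C@H](Cc3ccoc3)O[Si](C)(C)C(C)(C)C
F8 | step 13 | eight-membered 1,1,3,3-tetraisopropyldisiloxane-1,3-diyl dienol ether bridging O4 and O6 of 19 (cis enol ether) | C=C/C1=C(\C)[C@@H](O[Si](C(C)C)(C(C)C)O[Si](C(C)C)(C(C)C)O1)/C=C(/C)[C@@](C)(/C=C/B2OC(C)(C)C(C)(C)O2)[C@H](Cc3ccoc3)O[Si](C)(C)C(C)(C)C
F9 | step 13 | trans-fused cycloadduct with the tetraisopropyldisiloxanediyl bridge between O4 and O6 (1α-Bpin, 11-OTBS) | CC(C)[Si]5(C(C)C)OC1=CC[C@@H](B2OC(C)(C)C(C)(C)O2)[C@H]3[C@@]1(C)[C@@H](O[Si](C(C)C)(C(C)C)O5)C=C(C)[C@]3(C)[C@H](Cc4ccoc4)O[Si](C)(C)C(C)(C)C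
F10 | step 12 | (R)-4-benzyl-3-acyloxazolidin-2-one syn-aldol adduct of 16 (imide analogue of 19) | O=C(N1[C@H](Cc2ccccc2)COC1=O)[C@H](C)[C@@H](O)/C=C(/C)[C@@](C)(/C=C/B3OC(C)(C)C(C)(C)O3)[C@H](Cc4ccoc4)O[Si](C)(C)C(C)(C)C
F11 | step 12 | N-methoxy-N-methylamide (Weinreb amide) analogue of 19 | CON(C)C(=O)[C@H](C)[C@@H](O)/C=C(/C)[C@@](C)(/C=C/B3OC(C)(C)C(C)(C)O3)[C@H](Cc4ccoc4)O[Si](C)(C)C(C)(C)C
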